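**Retrosynthetic overview**
- The target is reached from its bis-MOM ether, and that from a skipped 6,9-diyne: one double syn semi-hydrogenation sets both Z alkenes, and acid then frees the phenols.
- Key disconnection C7′–C8′ (sp3–sp): a blue-light, copper-catalysed union of a 7-iodoheptyl arene with a terminal 1,4-diyne alcohol.
- Aryl half: 5-bromoresorcinol, MOM protection, then aryl Grignard plus 1,7-diiodoheptane under copper catalysis.
- Chiral half: (S)-propylene oxide, the only source of the C16′ stereocentre, opened at CH2 by a silyl-capped butynyl Grignard, then propargylated.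
- No ring is formed; the benzene ring is bought intact.

Assumption: the SMILES is read as the (16′S)-alcohol with 8′Z,11′Z alkenes, and 1,7-diiodoheptane is taken as purchasable. Compound numbers follow first appearance in the steps.

**Step 1**
Reactants: 1 5-bromoresorcinol
Product: 2 1-bromo-3,5-bis(methoxymethoxy)benzene
Conditions: NaH (2.4 equiv), MOMCl (2.4 equiv), DMF, 0 °C → rt
Reagents that add atoms: chloromethyl methyl ether (MOMCl), COCCl
Why: Williamson-type O-alkylation of both phenoxides gives base- and Grignard-stable acetals that come off later under mild acid.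

**Step 2**
Reactants: 2 1-bromo-3,5-bis(methoxymethoxy)benzene; 3 1,7-diiodoheptane
Product: 5 1-(7-iodoheptyl)-3,5-bis(methoxymethoxy)benzene, via aryl Grignard reagent 4 (not isolated)
Conditions: Mg, I2 (cat.), THF, 50 °C; then added slowly to 3 (3 equiv), Li2CuCl4 (3 mol %), THF/NMP, 0 °C → rt
Reagents that add atoms: none
Why: Kochi-type copper-catalysed Grignard–alkyl iodide cross-coupling; the excess of diiodide and inverse addition hold it at mono-arylation, and unreacted 3 is recovered.

**Step 3**
Reactants: 6 (S)-propylene oxide; 7 (4-bromobut-1-yn-1-yl)trimethylsilane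
Product: 10 (S)-hept-6-yn-2-ol, via butynyl Grignard reagent 8 (not isolated), via silyl-capped alkynol 9 (not isolated)
Conditions: 7, Mg, THF, 40 °C; CuI (10 mol %), then 6, −40 → 0 °C; then MeOH, K2CO3 (0.2 equiv), rt, same flask
Reagents that add atoms: none
Why: copper-catalysed SN2 epoxide opening by the Grignard at the unsubstituted CH2 leaves the C–O stereocentre untouched, so the (S) configuration is that of 6; methanolysis then removes the alkynyl silyl cap.

**Step 4**
Reactants: 10 (S)-hept-6-yn-2-ol; 11 propargyl bromide
Product: 13 (S)-deca-6,9-diyn-2-ol, via bis(bromomagnesium) alkynide alkoxide 12 (not isolated)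
Conditions: EtMgBr (2.1 equiv), THF, 0 → 50 °C; CuCl (10 mol %), then 11 (1.2 equiv), 50 °C
Reagents that add atoms: none
Why: copper-catalysed propargylation of an alkynyl Grignard is the classical entry to terminal 1,4-diynes; the magnesium alkoxide is a spectator and the stereocentre is not involved.

**Step 5**
Reactants: 5 1-(7-iodoheptyl)-3,5-bis(methoxymethoxy)benzene; 13 (S)-deca-6,9-diyn-2-ol (1.3 equiv)
Product: 14 (2S)-17-[3,5-bis(methoxymethoxy)phenyl]heptadeca-6,9-diyn-2-ol
Conditions: CuCl (10 mol %), 4,4′,4″-tri-tert-butyl-2,2′:6′,2″-terpyridine (10 mol %), K2CO3 (2 equiv), MeCN, blue LEDs (450 nm), 25 °C, Ar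
Reagents that add atoms: none
Why: Proposed new method: photoinduced copper-catalysed C(sp)–C(sp3) coupling on a terminal skipped (1,4-)diyne bearing a free secondary alcohol, a substrate class that strong-base acetylide alkylation cannot handle because the bis-propargylic CH2 is acidic; carbonate with CuCl/terpyridine forms the monovalent copper acetylide of 13, whose blue-light excited state transfers one electron to the primary C–I bond of 5, and the resulting primary alkyl radical (no fast cyclisation or 1,5-hydrogen-shift channel) is captured by the divalent copper acetylide, which releases the C7′–C8′ bond and returns monovalent copper; the remote stereocentre is untouched; the closest known reaction type is the photoinduced copper/terpyridine-catalysed Sonogashira-type alkylation of simple terminal alkynes with unactivated alkyl iodides.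

**Step 6**
Reactants: 14 (2S)-17-[3,5-bis(methoxymethoxy)phenyl]heptadeca-6,9-diyn-2-ol
Product: 15 (2S,6Z,9Z)-17-[3,5-bis(methoxymethoxy)phenyl]heptadeca-6,9-dien-2-ol
Conditions: H2 (1 atm), Ni(OAc)2·4H2O (20 mol %), NaBH4 (20 mol %), H2NCH2CH2NH2 (0.8 equiv), EtOH, rt; stopped after 2 equiv H2
Reagents that add atoms: none
Why: P-2 nickel (brown nickel boride poisoned by ethylenediamine) delivers H2 syn to each alkyne and releases the alkene, the standard semi-hydrogenation of skipped diynes to (Z,Z)-1,4-dienes.

**Step 7**
Reactants: 15 (2S,6Z,9Z)-17-[3,5-bis(methoxymethoxy)phenyl]heptadeca-6,9-dien-2-ol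
Product: 16 Hansfordiol D, 5-[(8Z,11Z,16S)-16-hydroxyheptadeca-8,11-dien-1-yl]benzene-1,3-diol
Conditions: conc. HCl (0.5 equiv), MeOH, 40 °C
Reagents that add atoms: none
Why: acid-catalysed acetal methanolysis (MOM cleavage) in a large excess of methanol traps the CH2 unit as dimethoxymethane; dilute acid at 40 °C leaves the skipped Z,Z-diene and the secondary alcohol untouched.

**Compound list**
1 | 5-bromoresorcinol (5-bromobenzene-1,3-diol) | Oc1cc(O)cc(Br)c1 | starting material
2 | 1-bromo-3,5-bis(methoxymethoxy)benzene | COCOc1cc(OCOC)cc(Br)c1 | intermediate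
3 | 1,7-diiodoheptane | ICCCCCCCI | starting material
4 | [3,5-bis(methoxymethoxy)phenyl]magnesium bromide | COCOc1cc(OCOC)cc([Mg]Br)c1 | intermediate
5 | 1-(7-iodoheptyl)-3,5-bis(methoxymethoxy)benzene | COCOc1cc(OCOC)cc(CCCCCCCI)c1 | intermediate
6 | (S)-propylene oxide, (S)-2-methyloxirane | C[C@H]1CO1 | starting material
7 | (4-bromobut-1-yn-1-yl)trimethylsilane | C[Si](C)(C)C#CCCBr | starting material
8 | [4-(trimethylsilyl)but-3-yn-1-yl]magnesium bromide | C[Si](C)(C)C#CCC[Mg]Br | intermediate
9 | (S)-7-(trimethylsilyl)hept-6-yn-2-ol | C[C@H](O)CCCC#C[Si](C)(C)C | intermediate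
10 | (S)-hept-6-yn-2-ol | C[C@H](O)CCCC#C | intermediate
11 | propargyl bromide (3-bromoprop-1-yne) | BrCC#C | starting material
12 | bromomagnesium (S)-7-(bromomagnesio)hept-6-yn-2-olate | C[C@H](O[Mg]Br)CCCC#C[Mg]Br | intermediate
13 | (S)-deca-6,9-diyn-2-ol | C[C@H](O)CCCC#CCC#C | intermediate
14 | (2S)-17-[3,5-bis(methoxymethoxy)phenyl]heptadeca-6,9-diyn-2-ol | C[C@H](O)CCCC#CCC#CCCCCCCCc1cc(OCOC)cc(OCOC)c1 | intermediate
15 | (2S,6Z,9Z)-17-[3,5-bis(methoxymethoxy)phenyl]heptadeca-6,9-dien-2-ol | C[C@H](O)CCC/C=C\C/C=C\CCCCCCCc1cc(OCOC)cc(OCOC)c1 | intermediate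
16 | Hansfordiol D, 5-[(8Z,11Z,16S)-16-hydroxyheptadeca-8,11-dien-1-yl]benzene-1,3-diol | C[C@H](O)CCC/C=C\C/C=C\CCCCCCCc1cc(O)cc(O)c1 | target

**Totals**
Total steps: 7. Longest linear sequence: 5 (steps 1, 2, 5, 6, 7 or steps 3, 4, 5, 6, 7).

**Steps most likely to fail, with fallbacks**

Step 5 (the proposed photochemical union). Risks are base- or copper-induced isomerisation of the terminal 1,4-diyne to an allene, hydrogen abstraction from its bis-propargylic CH2 by the alkyl radical, and alkyne oligomerisation. The fallback uses known chemistry only; it sets out from 5, uses 10 from step 3, and returns at 14, bypassing step 4 and compound 13. Iodide 5 is alkylated with dilithiated propargyl alcohol (HC≡CCH2OH, n-BuLi 2 equiv, THF/DMPU, −78 °C → rt) to give 10-[3,5-bis(methoxymethoxy)phenyl]dec-2-yn-1-ol F1. An Appel reaction (CBr4, PPh3, CH2Cl2, 0 °C) converts it into 1-(10-bromodec-8-yn-1-yl)-3,5-bis(methoxymethoxy)benzene F2. The thermal copper-mediated alkyne–propargyl bromide coupling (CuI, NaI, Cs2CO3, DMF, rt), which tolerates the free hydroxyl of 10, then joins F2 and 10 to give 14. The route becomes 8 steps.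

Step 4 (terminal skipped diyne). Risks are a second propargylation at the new terminal alkyne, SN2′ allene formation, and isomerisation of 13. The fallback sets out from 10 and returns at 13. Alkyne 10 is coupled with the silyl-capped electrophile 3-bromo-1-(trimethylsilyl)prop-1-yne under carbonate conditions (CuI, NaI, Cs2CO3, DMF, rt) to give (S)-10-(trimethylsilyl)deca-6,9-diyn-2-ol F3, which cannot react a second time. Buffered fluoride (Bu4NF/AcOH, THF, 0 °C) then uncaps F3 to 13 without exposing the diyne to free base.

Step 6 (double semi-hydrogenation). Risks are over-reduction, incomplete reduction to an enyne, and traces of E isomers that are hard to separate. The fallback sets out from 14 and returns at 15, replacing catalytic hydrogenation by stoichiometric syn-hydroboration and protonolysis. Dicyclohexylborane (3.3 equiv, THF, 0 °C → rt; one equivalent is taken up by the hydroxyl) adds once to each alkyne to give the tris(dicyclohexylboryl) adduct of 14 F4. It forms as a mixture of regioisomers that all lead to the same product. Acetic acid (50 °C) then replaces each C–B and the O–B bond by H with retention, giving 15; this sequence cannot over-reduce.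

**Further compounds**
F1 | step 5 | 10-[3,5-bis(methoxymethoxy)phenyl]dec-2-yn-1-ol | OCC#CCCCCCCCc1cc(OCOC)cc(OCOC)c1
F2 | step 5 | 1-(10-bromodec-8-yn-1-yl)-3,5-bis(methoxymethoxy)benzene | BrCC#CCCCCCCCc1cc(OCOC)cc(OCOC)c1
F3 | step 4 | (S)-10-(trimethylsilyl)deca-6,9-diyn-2-ol | C[C@H](O)CCCC#CCC#C[Si](C)(C)C
F4 | step 6 | tris(dicyclohexylboryl) adduct of 14 (O-boryl, alkenyl boron at C6 and C10; one regioisomer shown) | C[C@H](OB(C1CCCCC1)C1CCCCC1)CCC/C(B(C1CCCCC1)C1CCCCC1)=C\C/C=C(/B(C1CCCCC1)C1CCCCC1)CCCCCCCc1cc(OCOC)cc(OCOC)c1
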